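## The problem

The target is a sesquineolignan of three aryl units joined in two different ways. A guaiacylglycerol chain (ring A with C7, C8, C9) is tied through the oxygen on C8 to the 4-position of a syringyl ring B. Ring B sits on C2 of a 2,3-dihydrobenzofuran (O1, C2, C3, C3a) whose benzo ring C carries a methoxy and a formyl group and whose C3 carries the hydroxymethyl carbon C9'. There are four stereocentres in two pairs: C2/C3 (2R,3S, trans across the furan ring) and C7/C8 (7S,8R, erythro, i.e. 7-OH and 8-OAr anti in the extended chain). Within each pair one centre can steer the other (C2 directs C3 while the ring closes, C8 directs C7 in a carbonyl addition), but the flat ring B insulates the pairs from each other, so absolute configuration has to be brought in twice and independently. The ether oxygen of ring B lies between two methoxy groups, which makes the C8–O bond hard to form by displacement at a secondary carbon and argues for forming it early and through a metal-bound allyl. Several groups forbid rough treatment: the aryl aldehyde, the C7 carbinol para to a free phenol (quinone methide formation scrambles C7), the benzylic C2–O1 bond para to an oxygen of ring B (acid opens the furan ring), and any α-aryloxy carbonyl intermediate, which epimerises at C8. The feature that opens the route is at C3: its bonds to C3a of ring C and to the oxygenated C9' are the two ends of a vinyl group, so O1–C2(ring B)–C3–C9' maps onto an O-(1-arylallyl) ether of a phenol that carries a halogen at C3a. 5-Iodovanillin already holds O1, that halogen, the ring C methoxy group and the formyl carbon in the right places.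

## Retrosynthesis

**Unmasking.** Target 23 comes from dioxolane 22 by acetal hydrolysis, and 22 from the tris-silyl ether 21 by desilylation. Only O–Si and acetal C–O bonds are cut. Fluoride is used first, while the formyl group is still masked, and buffered acid last, so the free p-hydroxybenzyl alcohol meets nothing stronger than a pyridinium salt. The forward steps must leave C7 and the C2–O1 bond untouched.

**C7–ring A bond.** Cutting 21 between C7 and ring A gives the α-aryloxy aldehyde 17 and the aryl Grignard reagent 20, made from bromide 19 and ultimately from phenol 18. This cut is preferred to the neighbouring C7–C8 cut, because the usual syn-selective glycolate aldol would give the 7,8-syn (threo) series. It is also preferred to a late C8–O cut, which would ask the hindered ring B oxygen to displace at a secondary carbon. Addition to 17 under polar Felkin–Anh control gives the 7,8-anti (erythro) carbinol. Aldehyde 17 is simpler by one ring and one stereocentre. The forward reaction must avoid chelation and avoid enolising 17.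

**Formyl group from a vinyl group.** The formyl carbon of 17 is the internal carbon of a vinyl group in alkene 15; cleavage runs through diol 16. Alkene 15 is the silyl ether of alcohol 14, which comes from alkoxyamine 13 by reductive N–O cleavage. The C8 centre therefore travels through most of the synthesis as an allylic aryl ether, which cannot epimerise. The carbonyl appears only one step before it is used.

**Key disconnection.** In 13 the C3a–C3 bond and the C9'–O bond are cut together. This leads to the aryl iodide 11 and the aminoxyl radical 12 (TEMPO). Closures through O1–C2 need a preset C3 centre. A Heck closure from the same iodide would leave C9' unoxygenated and C3 trigonal. The radical route forms the ring, the C3 stereocentre and the C9' oxygen in one operation from an acyclic ether whose single stereocentre, C2, directs the closure. The forward reaction must give 5-exo closure, trans selectivity, and capture of the primary radical by 12 and not by tin hydride.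

**O1–C2 bond.** Ether 11 is cut at O1–C2 into the linear cinnamyl carbonate 7 and the lithium aryloxide 10, formed from phenol 9. Phenol 9 is the ethylene acetal of 5-iodovanillin 8. Iridium-catalysed allylic etherification sets C2 under catalyst control. The linear carbonate is chosen because both of its enantiotopic faces funnel through one π-allyl complex. A racemic branched 1-arylallyl carbonate would be a step shorter, but it reacts with this catalyst family largely with memory of its own configuration. The formyl group is masked before this step, because acetalisation afterwards would expose the ionisable bis-aryl allyl ether to acid.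

**Cinnamyl chain.** Carbonate 7 comes from allylic alcohol 6, 6 from the E-cinnamate 5, and 5 from aldehyde 4 by two-carbon olefination at the formyl carbon. These are routine operations. They are demanded by the need for the linear electrophile.

**O–C8 bond.** Aldehyde 4 is the silyl ether of alcohol 3. Cutting the O–C8 bond of 3 gives syringaldehyde 1 and racemic 2-vinyloxirane 2. The palladium-catalysed opening of the vinyl epoxide forms the hindered ether through a π-allyl complex, not through a displacement, and sets C8 by catalyst control. Doing this on the first day, on the cheapest material, has two advantages. Ring B never needs a phenol protecting group. The vinyl group of 3 serves as the latent C7 carbonyl.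

## Roads not taken

**Alternative 1:** The cut is the C7–O bond. A 7-deoxy chain carrying a tert-butyl carbonate on O9 (A1) would be oxidised with Ag2O at the ring A phenol to a para-quinone methide. The carbonate carbonyl oxygen adds to C7 in a 6-exo closure with loss of isobutene, giving the trans cyclic carbonate A2.
- Merits: C7 is set relative to C8 inside a six-membered ring with both substituents equatorial. This is arguably a firmer basis for the erythro relation than the open-chain addition used here. No organometallic reagent meets an epimerisable aldehyde.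
- Weak points: the quinone methide has a proton at C8, activated by the aryloxy group, and tautomerisation by its loss would erase C8. A guaiacyl phenol is oxidised less readily than a syringyl one. The carbonate oxygen is a feeble nucleophile. Making A1 needs the hindered ring B oxygen to displace at a secondary homobenzylic carbon, where elimination competes.
- Comparison: this road answers only the C7/C8 pair and still needs a separate construction of the dihydrobenzofuran. On C7 control it is at least as good in principle. Against that, the chosen plan sets a carbonyl addition of firm precedent, an oxidation–reduction corrective, and a C8–O bond formed without any displacement.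

**Alternative 2:** The cut takes O1–C2 and C3–C9' together, back to the E-hydroxystilbene A3, carbon monoxide and methanol. Under a divalent palladium salt such as Pd(OCOCF3)2 with an oxidant, the ring C phenol adds anti to the alkene at the carbon bearing ring B. The C3–palladium bond then inserts CO and methanolysis gives the trans ester A4.
- Merits: step economy is the best of all four roads. A3 is two or three steps from 5-iodovanillin, no tin is used, and C9' arrives with the ring.
- Weak points: the closure is 5-endo with respect to the alkene. The alkylpalladium at C3 has a syn hydrogen at C2, so β-hydride elimination with aromatisation of the furan ring competes directly with CO insertion. Enantiocontrol would rest on a chiral ligand for divalent palladium in a substrate class where no such control is established. The ester must later be reduced beside an aldehyde.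
- Comparison: if it worked it would be shorter. The chosen plan spends more steps but separates absolute control (iridium) from ring closure (radical), and its closure has no elimination channel.

**Alternative 3:** The cut is O1–C2 alone. The 1,2-diarylpropane A5, with C3 already set, would be oxidised with Ag2O at the ring B phenol to a para-quinone methide at the future C2. The ring C phenol adds in a 5-exo closure to give the trans dihydrobenzofuran A6.
- Merits: the closure is biomimetic and mild, the aldehyde needs no protection, no tin is used, and the trans relation can settle thermodynamically because the closure is reversible. In these respects it is better than the chosen plan.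
- Weak points: C3 must first be made enantioenriched, for instance by auxiliary-controlled benzylation, which costs several steps and a stoichiometric auxiliary. The quinone methide has a proton at C3 that is benzylic to ring C, and its loss would destroy the only stereocentre the step relies on. The ring C phenol, para to a formyl group, is a poor nucleophile.
- Comparison: overall length is similar. The chosen plan sets against the milder conditions a catalyst-controlled C2 and an irreversible closure that cannot erode either centre.

Key step: step 8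

## Route

Assumption: the sense of induction of the two chiral catalysts is taken from their usual facial models ((R,R)-diphosphine in step 1 giving the S ether, (Ra,Rc,Rc)-phosphoramidite in step 7 giving the R ether); if either descriptor is the other way round, the antipodal ligand is used with no other change.

Step 1
Reactants: 1 syringaldehyde; 2 2-vinyloxirane (racemic)
Product: 3 (S)-4-[(1-hydroxybut-3-en-2-yl)oxy]-3,5-dimethoxybenzaldehyde
Conditions: Pd2(dba)3·CHCl3 (1 mol %), (1R,2R)-N,N'-bis[2-(diphenylphosphino)-1-naphthoyl]cyclohexane-1,2-diamine (3 mol %), CH2Cl2, rt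
Reagents that add atoms: none
Why: Palladium-catalysed asymmetric allylic alkylation of a vinyl epoxide (dynamic kinetic asymmetric transformation): zerovalent palladium opens racemic 2 to equilibrating π-allyl alkoxides, the alkoxide deprotonates the acidic phenol of 1, and the ion-paired phenoxide is delivered to the proximal allyl terminus on the face set by the chiral diphosphine, giving C8 as S.

Step 2
Reactants: 3
Product: 4 (S)-3,5-dimethoxy-4-({1-[(triisopropylsilyl)oxy]but-3-en-2-yl}oxy)benzaldehyde
Conditions: i-Pr3SiCl, imidazole, DMF, rt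
Reagents that add atoms: triisopropylsilyl chloride, CC(C)[Si](Cl)(C(C)C)C(C)C
Why: Standard silylation of a primary alcohol; the triisopropylsilyl ether is chosen because it resists i-Bu2AlH, aryloxide, tin radicals and acetic acid and falls to fluoride at the end.

Step 3
Reactants: 4
Product: 5 ethyl (E)-3-[3,5-dimethoxy-4-({(S)-1-[(triisopropylsilyl)oxy]but-3-en-2-yl}oxy)phenyl]acrylate
Conditions: (EtO)2P(O)CH2CO2Et, NaH, THF, 0 °C to rt
Reagents that add atoms: triethyl phosphonoacetate, CCOC(=O)CP(=O)(OCC)OCC
Why: Horner–Wadsworth–Emmons olefination; the stabilised phosphonate anion gives the E-cinnamate, and the C8 hydrogen is not acidic enough to be at risk.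

Step 4
Reactants: 5
Product: 6 (E)-3-[3,5-dimethoxy-4-({(S)-1-[(triisopropylsilyl)oxy]but-3-en-2-yl}oxy)phenyl]prop-2-en-1-ol
Conditions: i-Bu2AlH, CH2Cl2, −78 °C; Rochelle salt work-up
Reagents that add atoms: none
Why: 1,2-Reduction of an α,β-unsaturated ester by i-Bu2AlH at low temperature gives the E-allylic alcohol; the silyl ether, aryl ethers and terminal alkene are inert.

Step 5
Reactants: 6
Product: 7 (E)-3-[3,5-dimethoxy-4-({(S)-1-[(triisopropylsilyl)oxy]but-3-en-2-yl}oxy)phenyl]allyl methyl carbonate
Conditions: ClCO2Me, pyridine, CH2Cl2, 0 °C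
Reagents that add atoms: methyl chloroformate, COC(Cl)=O
Why: Acylation of the primary allylic alcohol installs the leaving group for step 7; the linear E isomer is used because it converges on one π-allyl face under catalyst control.

Step 6
Reactants: 8 5-iodovanillin
Product: 9 4-(1,3-dioxolan-2-yl)-2-iodo-6-methoxyphenol
Conditions: HOCH2CH2OH, p-TsOH·H2O (cat.), PhMe, Dean–Stark reflux; Et3N quench
Reagents that add atoms: ethylene glycol, OCCO
Why: Acid-catalysed acetalisation with azeotropic removal of water; the dioxolane makes the aryloxide a better nucleophile for step 7 and shields the formyl carbon from the Grignard reagent of step 13, and the product is kept under basic work-up because phenolic acetals hydrolyse easily.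

Step 7
Reactants: 7; 9
Product: 11 (R)-1-[3,5-dimethoxy-4-({(S)-1-[(triisopropylsilyl)oxy]but-3-en-2-yl}oxy)phenyl]allyl 4-(1,3-dioxolan-2-yl)-2-iodo-6-methoxyphenyl ether, via lithium aryloxide 10 (not isolated)
Conditions: 9, LiN(SiMe3)2, THF, 0 °C; then 7, [Ir(cod)Cl]2 (2 mol %), (Ra)-binaphthol N,N-bis[(R)-1-phenylethyl]phosphoramidite (4 mol %), n-PrNH2 (activator), THF, rt to 50 °C
Reagents that add atoms: none
Why: Iridium-catalysed asymmetric allylic etherification of a linear cinnamyl carbonate with a lithium aryloxide: the cyclometalated iridium phosphoramidite ionises 7, and 10 attacks the aryl-bearing allyl terminus (branched product) on the ligand-defined face, setting C2 as R; ortho-halo and ortho-alkoxy aryloxides belong to the known scope, and the aryl iodide should not add to monovalent iridium under these conditions.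

Step 8
Reactants: 11; 12 TEMPO (2,2,6,6-tetramethylpiperidin-1-oxyl)
Product: 13 trans-(2R,3S)-2-[3,5-dimethoxy-4-({(S)-1-[(triisopropylsilyl)oxy]but-3-en-2-yl}oxy)phenyl]-5-(1,3-dioxolan-2-yl)-7-methoxy-3-[(2,2,6,6-tetramethylpiperidin-1-yloxy)methyl]-2,3-dihydrobenzofuran
Conditions: Bu3SnH (added in portions), excess 12, degassed PhH, 70 °C
Reagents that add atoms: none
Why: Tin hydride/aminoxyl aryl radical cyclisation: Bu3SnH reduces 12 to its hydroxylamine and releases Bu3Sn radicals, which abstract iodine from 11 to give a σ-aryl radical at C3a. This radical adds to the internal carbon of the neighbouring allyl ether vinyl group in the 5-exo-trig mode, forming the C3a–C3 bond and the dihydrofuran ring irreversibly, and the resulting primary C9' radical is captured by 12 to form the C9'–O bond before hydrogen transfer from tin can compete. The closest known reaction type is the Bu3SnH/TEMPO cyclisation of ortho-haloaryl allyl ethers and N-allylanilides to 3-(aminoxymethyl) dihydrobenzofurans and indolines. The new stereocentre C3 is controlled by C2: in the early chair-like transition state ring B lies pseudo-equatorial and the vinyl group turns its terminal CH2 away from it to avoid allylic strain, so C9' ends up trans to ring B (3S). The step needs 5-exo over 6-endo closure, cyclisation ahead of direct capture of the aryl radical by 12, and reaction at the allyl ether vinyl group only. The first two follow from the short tether and from a closure rate (of the order of 10^9 s^-1 for this radical class) that exceeds bimolecular capture at the working concentration of 12. The third follows from geometry, since the butenyl vinyl group on the ring B oxygen is out of reach and stannyl radical addition to an unactivated alkene is far slower than its reaction with 11 or 12. The C2–H bond is safe because its abstraction would need a strained 1,4-hydrogen shift, and C8 takes no part.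

Step 9
Reactants: 13
Product: 14 {(2R,3S)-2-[3,5-dimethoxy-4-({(S)-1-[(triisopropylsilyl)oxy]but-3-en-2-yl}oxy)phenyl]-5-(1,3-dioxolan-2-yl)-7-methoxy-2,3-dihydrobenzofuran-3-yl}methanol
Conditions: Zn dust, AcOH, dry THF, 40–50 °C; filtration into cold aqueous NaHCO3
Reagents that add atoms: none
Why: Reductive N–O cleavage of the alkoxyamine by zinc in acetic acid, the standard unmasking of aminoxyl-trapped radicals; water is excluded and the work-up buffered so that the dioxolane persists, and the triisopropylsilyl ether and allylic aryl ether are stable.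

Step 10
Reactants: 14
Product: 15 (2R,3S)-3-{[(tert-butyldimethylsilyl)oxy]methyl}-2-[3,5-dimethoxy-4-({(S)-1-[(triisopropylsilyl)oxy]but-3-en-2-yl}oxy)phenyl]-5-(1,3-dioxolan-2-yl)-7-methoxy-2,3-dihydrobenzofuran
Conditions: t-BuMe2SiCl, imidazole, DMF, rt
Reagents that add atoms: tert-butyldimethylsilyl chloride, CC(C)(C)[Si](C)(C)Cl
Why: Standard silylation of the primary C9' alcohol, so that only one hydroxyl (C7) is free after the Grignard step.

Step 11
Reactants: 15
Product: 17 (R)-2-{4-[(2R,3S)-3-{[(tert-butyldimethylsilyl)oxy]methyl}-5-(1,3-dioxolan-2-yl)-7-methoxy-2,3-dihydrobenzofuran-2-yl]-2,6-dimethoxyphenoxy}-3-[(triisopropylsilyl)oxy]propanal, via vicinal diol 16 (not isolated)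
Conditions: K2OsO4·2H2O (cat.), NaIO4, 2,6-lutidine, dioxane/H2O, rt
Reagents that add atoms: osmium tetroxide (formed in the flask from K2OsO4·2H2O and NaIO4; supplies the carbonyl oxygen), O=[Os](=O)(=O)=O
Why: Lemieux–Johnson oxidative cleavage: osmium-catalysed dihydroxylation of the only remaining alkene and periodate glycol fission give the α-aryloxy aldehyde without the risk that ozone poses to three electron-rich arenes; 2,6-lutidine buffers the medium so that the acetal and the C8 configuration survive.

Step 12
Reactants: 18 4-bromo-2-methoxyphenol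
Product: 19 (4-bromo-2-methoxyphenoxy)(tert-butyl)dimethylsilane
Conditions: t-BuMe2SiCl, imidazole, DMF, rt
Reagents that add atoms: tert-butyldimethylsilyl chloride, CC(C)(C)[Si](C)(C)Cl
Why: Standard phenol silylation; the silyl ether tolerates magnesium insertion and leaves with the other silyl groups in step 14.

Step 13
Reactants: 17; 19
Product: 21 (1S,2R)-1-{4-[(tert-butyldimethylsilyl)oxy]-3-methoxyphenyl}-2-{4-[(2R,3S)-3-{[(tert-butyldimethylsilyl)oxy]methyl}-5-(1,3-dioxolan-2-yl)-7-methoxy-2,3-dihydrobenzofuran-2-yl]-2,6-dimethoxyphenoxy}-3-[(triisopropylsilyl)oxy]propan-1-ol, via aryl Grignard reagent 20 (not isolated)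
Conditions: 19, Mg, BrCH2CH2Br (cat.), THF, reflux; then 17, THF, −78 °C; aqueous NH4Cl
Reagents that add atoms: none
Why: Grignard addition under polar Felkin–Anh control: the hindered, poorly chelating aryloxy group lies antiperiplanar to the incoming aryl nucleophile with the silyloxymethyl group inside, so attack on the (R)-aldehyde gives the 7,8-anti (erythro) carbinol with C7 as S; the silyl ethers rule out chelation and the dioxolane masks the other formyl group.

Step 14
Reactants: 21
Product: 22 (1S,2R)-2-{4-[(2R,3S)-5-(1,3-dioxolan-2-yl)-3-(hydroxymethyl)-7-methoxy-2,3-dihydrobenzofuran-2-yl]-2,6-dimethoxyphenoxy}-1-(4-hydroxy-3-methoxyphenyl)propane-1,3-diol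
Conditions: Bu4NF, AcOH, THF, 0 °C to rt
Reagents that add atoms: none
Why: Fluoride cleavage of the two primary silyl ethers and the aryl silyl ether; acetic acid buffers the liberated phenoxide so that the p-hydroxybenzyl alcohol does not ionise to a quinone methide.

Step 15
Reactants: 22
Product: 23 (2R,3S)-2-(4-{[(1S,2R)-1,3-dihydroxy-1-(4-hydroxy-3-methoxyphenyl)propan-2-yl]oxy}-3,5-dimethoxyphenyl)-3-(hydroxymethyl)-7-methoxy-2,3-dihydrobenzofuran-5-carbaldehyde (target)
Conditions: pyridinium p-toluenesulfonate (cat.), acetone/H2O, rt
Reagents that add atoms: water, O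
Why: Mild acid-catalysed hydrolysis of an electron-rich aryl dioxolane, which should be far faster than ionisation at C7 or opening of the C2–O1 bond; no stereocentre is touched.

## Compound list

1 | syringaldehyde | COc1cc(C=O)cc(OC)c1O | starting material
2 | 2-vinyloxirane (racemic) | C=CC1CO1 | starting material
3 | (S)-4-[(1-hydroxybut-3-en-2-yl)oxy]-3,5-dimethoxybenzaldehyde | C=C[C@@H](CO)Oc1c(OC)cc(C=O)cc1OC | intermediate
4 | (S)-3,5-dimethoxy-4-({1-[(triisopropylsilyl)oxy]but-3-en-2-yl}oxy)benzaldehyde | C=C[C@@H](CO[Si](C(C)C)(C(C)C)C(C)C)Oc1c(OC)cc(C=O)cc1OC | intermediate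
5 | ethyl (E)-3-[3,5-dimethoxy-4-({(S)-1-[(triisopropylsilyl)oxy]but-3-en-2-yl}oxy)phenyl]acrylate | C=C[C@@H](CO[Si](C(C)C)(C(C)C)C(C)C)Oc1c(OC)cc(/C=C/C(=O)OCC)cc1OC | intermediate
6 | (E)-3-[3,5-dimethoxy-4-({(S)-1-[(triisopropylsilyl)oxy]but-3-en-2-yl}oxy)phenyl]prop-2-en-1-ol | C=C[C@@H](CO[Si](C(C)C)(C(C)C)C(C)C)Oc1c(OC)cc(/C=C/CO)cc1OC | intermediate
7 | (E)-3-[3,5-dimethoxy-4-({(S)-1-[(triisopropylsilyl)oxy]but-3-en-2-yl}oxy)phenyl]allyl methyl carbonate | C=C[C@@H](CO[Si](C(C)C)(C(C)C)C(C)C)Oc1c(OC)cc(/C=C/COC(=O)OC)cc1OC | intermediate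
8 | 5-iodovanillin | COc1cc(C=O)cc(I)c1O | starting material
9 | 4-(1,3-dioxolan-2-yl)-2-iodo-6-methoxyphenol | COc1cc(C2OCCO2)cc(I)c1O | intermediate
10 | lithium 4-(1,3-dioxolan-2-yl)-2-iodo-6-methoxyphenoxide | COc1cc(C2OCCO2)cc(I)c1[O-].[Li+] | intermediate
11 | (R)-1-[3,5-dimethoxy-4-({(S)-1-[(triisopropylsilyl)oxy]but-3-en-2-yl}oxy)phenyl]allyl 4-(1,3-dioxolan-2-yl)-2-iodo-6-methoxyphenyl ether | C=C[C@@H](CO[Si](C(C)C)(C(C)C)C(C)C)Oc1c(OC)cc([C@@H](C=C)Oc2c(OC)cc(C3OCCO3)cc2I)cc1OC | intermediate
12 | TEMPO (2,2,6,6-tetramethylpiperidin-1-oxyl) | CC1(C)CCCC(C)(C)N1[O] | starting material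
13 | trans-(2R,3S)-2-[3,5-dimethoxy-4-({(S)-1-[(triisopropylsilyl)oxy]but-3-en-2-yl}oxy)phenyl]-5-(1,3-dioxolan-2-yl)-7-methoxy-3-[(2,2,6,6-tetramethylpiperidin-1-yloxy)methyl]-2,3-dihydrobenzofuran | C=C[C@@H](CO[Si](C(C)C)(C(C)C)C(C)C)Oc1c(OC)cc([C@@H]2Oc3c(OC)cc(C4OCCO4)cc3[C@H]2CON5C(C)(C)CCCC5(C)C)cc1OC | intermediate
14 | {(2R,3S)-2-[3,5-dimethoxy-4-({(S)-1-[(triisopropylsilyl)oxy]but-3-en-2-yl}oxy)phenyl]-5-(1,3-dioxolan-2-yl)-7-methoxy-2,3-dihydrobenzofuran-3-yl}methanol | C=C[C@@H](CO[Si](C(C)C)(C(C)C)C(C)C)Oc1c(OC)cc([C@@H]2Oc3c(OC)cc(C4OCCO4)cc3[C@H]2CO)cc1OC | intermediate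
15 | (2R,3S)-3-{[(tert-butyldimethylsilyl)oxy]methyl}-2-[3,5-dimethoxy-4-({(S)-1-[(triisopropylsilyl)oxy]but-3-en-2-yl}oxy)phenyl]-5-(1,3-dioxolan-2-yl)-7-methoxy-2,3-dihydrobenzofuran | C=C[C@@H](CO[Si](C(C)C)(C(C)C)C(C)C)Oc1c(OC)cc([C@@H]2Oc3c(OC)cc(C4OCCO4)cc3[C@H]2CO[Si](C)(C)C(C)(C)C)cc1OC | intermediate
16 | (3R)-3-{4-[(2R,3S)-3-{[(tert-butyldimethylsilyl)oxy]methyl}-5-(1,3-dioxolan-2-yl)-7-methoxy-2,3-dihydrobenzofuran-2-yl]-2,6-dimethoxyphenoxy}-4-[(triisopropylsilyl)oxy]butane-1,2-diol (both C2 epimers) | OCC(O)[C@@H](CO[Si](C(C)C)(C(C)C)C(C)C)Oc1c(OC)cc([C@@H]2Oc3c(OC)cc(C4OCCO4)cc3[C@H]2CO[Si](C)(C)C(C)(C)C)cc1OC | intermediate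
17 | (R)-2-{4-[(2R,3S)-3-{[(tert-butyldimethylsilyl)oxy]methyl}-5-(1,3-dioxolan-2-yl)-7-methoxy-2,3-dihydrobenzofuran-2-yl]-2,6-dimethoxyphenoxy}-3-[(triisopropylsilyl)oxy]propanal | O=C[C@@H](CO[Si](C(C)C)(C(C)C)C(C)C)Oc1c(OC)cc([C@@H]2Oc3c(OC)cc(C4OCCO4)cc3[C@H]2CO[Si](C)(C)C(C)(C)C)cc1OC | intermediate
18 | 4-bromo-2-methoxyphenol | COc1cc(Br)ccc1O | starting material
19 | (4-bromo-2-methoxyphenoxy)(tert-butyl)dimethylsilane | COc1cc(Br)ccc1O[Si](C)(C)C(C)(C)C | intermediate
20 | {4-[(tert-butyldimethylsilyl)oxy]-3-methoxyphenyl}magnesium bromide | COc1cc([Mg]Br)ccc1O[Si](C)(C)C(C)(C)C | intermediate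
21 | (1S,2R)-1-{4-[(tert-butyldimethylsilyl)oxy]-3-methoxyphenyl}-2-{4-[(2R,3S)-3-{[(tert-butyldimethylsilyl)oxy]methyl}-5-(1,3-dioxolan-2-yl)-7-methoxy-2,3-dihydrobenzofuran-2-yl]-2,6-dimethoxyphenoxy}-3-[(triisopropylsilyl)oxy]propan-1-ol | COc1cc([C@H](O)[C@@H](CO[Si](C(C)C)(C(C)C)C(C)C)Oc2c(OC)cc([C@@H]3Oc4c(OC)cc(C5OCCO5)cc4[C@H]3CO[Si](C)(C)C(C)(C)C)cc2OC)ccc1O[Si](C)(C)C(C)(C)C | intermediate
22 | (1S,2R)-2-{4-[(2R,3S)-5-(1,3-dioxolan-2-yl)-3-(hydroxymethyl)-7-methoxy-2,3-dihydrobenzofuran-2-yl]-2,6-dimethoxyphenoxy}-1-(4-hydroxy-3-methoxyphenyl)propane-1,3-diol | COc1cc([C@H](O)[C@@H](CO)Oc2c(OC)cc([C@@H]3Oc4c(OC)cc(C5OCCO5)cc4[C@H]3CO)cc2OC)ccc1O | intermediate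
23 | (2R,3S)-2-(4-{[(1S,2R)-1,3-dihydroxy-1-(4-hydroxy-3-methoxyphenyl)propan-2-yl]oxy}-3,5-dimethoxyphenyl)-3-(hydroxymethyl)-7-methoxy-2,3-dihydrobenzofuran-5-carbaldehyde | COc1cc([C@H](O)[C@@H](CO)Oc2c(OC)cc([C@@H]3Oc4c(OC)cc(C=O)cc4[C@H]3CO)cc2OC)ccc1O | target

## Step count and risks

Total step count: 15. Longest linear sequence: 13 steps from syringaldehyde (steps 1–5, 7–11, 13–15). Steps 6 and 12 prepare the two side fragments.

**Step 8 (key step).**
- Risk: insufficient facial discrimination in the ring closure, so that the cis C3 epimer forms beside the trans one. If the concentration of 12 is set too high, the aryl radical may also be captured before it cyclises.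
- Fallback: thermodynamic instead of kinetic control of C3. It sets out from alcohol 14, carried through step 9 as the epimer mixture. Dess–Martin periodinane oxidises it to the (2R,3R)-2-aryl-5-(1,3-dioxolan-2-yl)-7-methoxy-2,3-dihydrobenzofuran-3-carbaldehyde F1 and its C3 epimer. DBU equilibrates the formyl-bearing benzylic C3 towards the more stable trans aldehyde F1. NaBH4 reduction comes back to the route at 14 as the trans isomer.

**Step 7.**
- Risk: sluggish attack of the doubly ortho-substituted aryloxide, and erosion of enantiomeric and regiochemical purity through re-ionisation of the electron-rich branched ether by the catalyst.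
- Fallback: a displacement with inversion on a resolved alcohol in place of metal-allyl chemistry. It sets out from aldehyde 4. Vinylmagnesium bromide gives 1-aryl-prop-2-en-1-ol F2 as a mixture of carbinol epimers. Lipase B from Candida antarctica with vinyl acetate should acylate the (R)-carbinol to the (R)-acetate F3, by the empirical rule for secondary carbinols with a large aryl and a small vinyl group, leaving the (S)-alcohol F4. Mitsunobu etherification of F4 with phenol 9 (PPh3, diisopropyl azodicarboxylate) inverts the carbinol and comes back to the route at 11.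

**Step 1.**
- Risk: poor regiocontrol (attack at the distal allyl terminus) or poor enantioface selection with a hindered, weakly nucleophilic phenoxide.
- Fallback: chiral-pool material and an inverting displacement. Commercial (R)-but-3-ene-1,2-diol F5 is silylated at the primary hydroxyl (i-Pr3SiCl, imidazole) to (R)-1-[(triisopropylsilyl)oxy]but-3-en-2-ol F6. F6 is coupled with syringaldehyde 1 under Mitsunobu conditions with inversion. The fallback sets out from 1 and comes back to the route at 4, bypassing 3.

**Step 13.**
- Risk: loss of Felkin–Anh control through partial chelation, and enolisation of 17 by the basic reagent, which would epimerise C8.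
- Fallback: C7 is set by hydride delivery instead of by carbon–carbon bond formation. It sets out from 21 obtained as a C7 epimer mixture. Dess–Martin periodinane gives the (R)-1-aryl-2-aryloxy-3-silyloxypropan-1-one F7. Reduction with Zn(BH4)2 in ether, under chelation between the carbonyl and the α-aryloxy oxygen, should favour the anti (erythro) carbinol and comes back to the route at 21.

**Step 9.**
- Risk: loss of the dioxolane by acid-promoted hydrolysis during the N–O cleavage.
- Fallback: the hydrolysis is accepted and the acetal reinstalled. It sets out from 13. Zinc in aqueous acetic acid gives the 3-(hydroxymethyl)-2,3-dihydrobenzofuran-5-carbaldehyde F8. Silylation (t-BuMe2SiCl, imidazole) gives the silyl ether aldehyde F9. Aprotic acetalisation with Me3SiOCH2CH2OSiMe3 and catalytic Me3SiOSO2CF3 at −78 °C comes back to the route at 15.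

## Further compounds

F1 | step 8 | (2R,3R)-2-[3,5-dimethoxy-4-({(S)-1-[(triisopropylsilyl)oxy]but-3-en-2-yl}oxy)phenyl]-5-(1,3-dioxolan-2-yl)-7-methoxy-2,3-dihydrobenzofuran-3-carbaldehyde (trans) | C=C[C@@H](CO[Si](C(C)C)(C(C)C)C(C)C)Oc1c(OC)cc([C@@H]2Oc3c(OC)cc(C4OCCO4)cc3[C@H]2C=O)cc1OC
F2 | step 7 | 1-[3,5-dimethoxy-4-({(S)-1-[(triisopropylsilyl)oxy]but-3-en-2-yl}oxy)phenyl]prop-2-en-1-ol (both carbinol epimers) | C=C[C@@H](CO[Si](C(C)C)(C(C)C)C(C)C)Oc1c(OC)cc(C(O)C=C)cc1OC
F3 | step 7 | (R)-1-[3,5-dimethoxy-4-({(S)-1-[(triisopropylsilyl)oxy]but-3-en-2-yl}oxy)phenyl]allyl acetate | C=C[C@@H](CO[Si](C(C)C)(C(C)C)C(C)C)Oc1c(OC)cc([C@@H](C=C)OC(C)=O)cc1OC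
F4 | step 7 | (S)-1-[3,5-dimethoxy-4-({(S)-1-[(triisopropylsilyl)oxy]but-3-en-2-yl}oxy)phenyl]prop-2-en-1-ol | C=C[C@@H](CO[Si](C(C)C)(C(C)C)C(C)C)Oc1c(OC)cc([C@H](C=C)O)cc1OC
F5 | step 1 | (R)-but-3-ene-1,2-diol | C=C[C@@H](O)CO
F6 | step 1 | (R)-1-[(triisopropylsilyl)oxy]but-3-en-2-ol | C=C[C@@H](O)CO[Si](C(C)C)(C(C)C)C(C)C
F7 | step 13 | (R)-1-{4-[(tert-butyldimethylsilyl)oxy]-3-methoxyphenyl}-2-{4-[(2R,3S)-3-{[(tert-butyldimethylsilyl)oxy]methyl}-5-(1,3-dioxolan-2-yl)-7-methoxy-2,3-dihydrobenzofuran-2-yl]-2,6-dimethoxyphenoxy}-3-[(triisopropylsilyl)oxy]propan-1-one | COc1cc(C(=O)[C@@H](CO[Si](C(C)C)(C(C)C)C(C)C)Oc2c(OC)cc([C@@H]3Oc4c(OC)cc(C5OCCO5)cc4[C@H]3CO[Si](C)(C)C(C)(C)C)cc2OC)ccc1O[Si](C)(C)C(C)(C)C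
F8 | step 9 | (2R,3S)-2-[3,5-dimethoxy-4-({(S)-1-[(triisopropylsilyl)oxy]but-3-en-2-yl}oxy)phenyl]-3-(hydroxymethyl)-7-methoxy-2,3-dihydrobenzofuran-5-carbaldehyde | C=C[C@@H](CO[Si](C(C)C)(C(C)C)C(C)C)Oc1c(OC)cc([C@@H]2Oc3c(OC)cc(C=O)cc3[C@H]2CO)cc1OC
F9 | step 9 | (2R,3S)-3-{[(tert-butyldimethylsilyl)oxy]methyl}-2-[3,5-dimethoxy-4-({(S)-1-[(triisopropylsilyl)oxy]but-3-en-2-yl}oxy)phenyl]-7-methoxy-2,3-dihydrobenzofuran-5-carbaldehyde | C=C[C@@H](CO[Si](C(C)C)(C(C)C)C(C)C)Oc1c(OC)cc([C@@H]2Oc3c(OC)cc(C=O)cc3[C@H]2CO[Si](C)(C)C(C)(C)C)cc1OC
A1 | alternative 1 | 7-deoxy precursor with tert-butyl carbonate on O9 (8S; same spatial arrangement at C8 as the target), ring A phenol free | COc1cc(C[C@@H](COC(=O)OC(C)(C)C)Oc2c(OC)cc([C@@H]3Oc4c(OC)cc(C5OCCO5)cc4[C@H]3CO[Si](C)(C)C(C)(C)C)cc2OC)ccc1O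
A2 | alternative 1 | (7S,8R) 7,9-cyclic carbonate (trans-4-aryl-5-aryloxy-1,3-dioxan-2-one) of the protected target | COc1cc([C@@H]2OC(=O)OC[C@H]2Oc3c(OC)cc([C@@H]4Oc5c(OC)cc(C6OCCO6)cc5[C@H]4CO[Si](C)(C)C(C)(C)C)cc3OC)ccc1O
A3 | alternative 2 | (E)-3-[3,5-dimethoxy-4-(triisopropylsilyloxy)styryl]-4-hydroxy-5-methoxybenzaldehyde | COc1cc(C=O)cc(/C=C/c2cc(OC)c(O[Si](C(C)C)(C(C)C)C(C)C)c(OC)c2)c1O
A4 | alternative 2 | methyl trans-(2R)-2-(3,5-dimethoxy-4-triisopropylsilyloxyphenyl)-5-formyl-7-methoxy-2,3-dihydrobenzofuran-3-carboxylate | COc1cc([C@@H]2Oc3c(OC)cc(C=O)cc3[C@H]2C(=O)OC)cc(OC)c1O[Si](C(C)C)(C(C)C)C(C)C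
A5 | alternative 3 | (S)-3-[1-(tert-butyldimethylsilyloxy)-3-(4-hydroxy-3,5-dimethoxyphenyl)propan-2-yl]-4-hydroxy-5-methoxybenzaldehyde | COc1cc(C[C@H](CO[Si](C)(C)C(C)(C)C)c2cc(C=O)cc(OC)c2O)cc(OC)c1O
A6 | alternative 3 | (2R,3S)-2-(4-hydroxy-3,5-dimethoxyphenyl)-3-(tert-butyldimethylsilyloxymethyl)-7-methoxy-2,3-dihydrobenzofuran-5-carbaldehyde | COc1cc([C@@H]2Oc3c(OC)cc(C=O)cc3[C@H]2CO[Si](C)(C)C(C)(C)C)cc(OC)c1O
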